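**Retrosynthetic overview**

1. Endgame: target ⇐ acetonide hydrolysis ⇐ HWE methylenation (C11=C13) of a C11 dimethyl phosphonate ⇐ Mitsunobu esterification at C8 (inversion) ⇐ methanolysis of a five-membered cyclic phosphonate that links O8 to C11.
2. Ten-membered ring (formed third): NHK closure of C4–C5 between the (Z)-C3=C4 alkenyl iodide and the C5 aldehyde; the C5 carbinol is then set by oxidation/CBS reduction.
3. Key disconnection (two rings formed second, together): O6–C6 and C11–C7 by an Mn(III)/Cu(II) oxidative radical–polar annulation of an (E)-C6=C7 allylic phosphonoacetate tethered through P to O8. A 5-exo radical closure gives the 1,2-oxaphospholane (O8–C8–C7–C11–P), then lactonisation gives the butyrolactone (O6–C6–C7–C11–C12).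
4. Enabling feature: the C8 oxygen lies 1,2 to C7 and 1,3 to C6 (array O8–C8–C7–C6). A one-atom P link from O8 therefore puts C11 on C7 and its carboxyl on C6; the same phosphorus is the latent C11=C13 methylene, and C8 relays its configuration to C7 and C6.
5. Chain: (R)-mevalonolactone maps onto C8–C9–C10(CH3,OH)–C1–C2; two propargyl ethers add C3–C4–C15 (Noyori reduction, Red-Al/I2) and C5–C6–C7 (asymmetric alkenylzinc addition). The first ring formed is the protecting C2/C10 dioxane.

Key step: step 11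

Remark (numbering): atoms keep the germacrane locants of the target (ring C1–C10; C11/C12/C13 = lactone α-carbon, carbonyl and methylene; C14 = methyl on C10; C15 = CH2O on C4; On = oxygen on Cn). TES = triethylsilyl, TBDPS = tert-butyldiphenylsilyl, PMB = 4-methoxybenzyl. CIP descriptors are those of each compound and can change with substitution although the centre is untouched.

Remark (assumption): compounds 4, 11, 15 and 28, (+)-MIB and the (R,R)-Noyori catalyst are taken as commercially available.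

**Route**

Step 1
Reactants: 1 (R)-mevalonolactone
Product: 2 (3R)-3,5-dihydroxy-N-methoxy-N,3-dimethylpentanamide
Conditions: MeNH(OMe)·HCl, i-PrMgCl, THF, −20 → 0 °C; crude used at once
Reagents that add atoms: N,O-dimethylhydroxylamine hydrochloride, Cl.CNOC
Why: Weinreb amide formation by aminolysis of the lactone with the magnesium amide; the chiral-pool centre (future C10) is not touched.

Step 2
Reactants: 2 (3R)-3,5-dihydroxy-N-methoxy-N,3-dimethylpentanamide
Product: 3 (3R)-3-hydroxy-N-methoxy-N,3-dimethyl-5-(triethylsilyloxy)pentanamide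
Conditions: TESCl, imidazole, CH2Cl2, 0 °C
Reagents that add atoms: chlorotriethylsilane, CC[Si](Cl)(CC)CC
Why: Chemoselective silylation of the primary over the tertiary hydroxyl, which also stops relactonisation.

Step 3
Reactants: 3 (3R)-3-hydroxy-N-methoxy-N,3-dimethyl-5-(triethylsilyloxy)pentanamide; 4 tert-butyldiphenyl(prop-2-yn-1-yloxy)silane
Product: 5 (6R)-1-(TBDPS-oxy)-6-hydroxy-6-methyl-8-(TES-oxy)oct-2-yn-4-one
Conditions: 4 (3 equiv), n-BuLi, THF, −78 °C; then 3, −78 → −20 °C; aq. NH4Cl; used without delay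
Reagents that add atoms: none
Why: Weinreb ketone synthesis with the lithium acetylide (one equivalent is spent on the tertiary OH); the chelated tetrahedral intermediate should stop the addition at the ynone.

Step 4
Reactants: 5 (6R)-1-(TBDPS-oxy)-6-hydroxy-6-methyl-8-(TES-oxy)oct-2-yn-4-one
Product: 6 (4R,6R)-1-(TBDPS-oxy)-6-methyl-8-(TES-oxy)oct-2-yne-4,6-diol
Conditions: RuCl[(R,R)-TsDPEN](p-cymene) (2 mol %), i-PrOH, 23 °C
Reagents that add atoms: none
Why: Noyori asymmetric transfer hydrogenation of an alkynyl ketone; the (R,R)-catalyst, with the alkyne as the π-group, should deliver hydride to give the (R)-propargylic alcohol (C2) under catalyst control.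

Step 5
Reactants: 6 (4R,6R)-1-(TBDPS-oxy)-6-methyl-8-(TES-oxy)oct-2-yne-4,6-diol
Product: 8 (2Z,4R,6R)-1-(TBDPS-oxy)-2-iodo-6-methyl-8-(TES-oxy)oct-2-ene-4,6-diol, via sodium alkenylaluminate 7 (not isolated)
Conditions: Red-Al (3.5 equiv), THF, 0 → 23 °C; then I2, THF, −78 → 0 °C
Reagents that add atoms: iodine, II
Why: Hydroxyl-directed trans-hydroalumination of the propargylic alcohol places Al on C4 inside a five-membered alkoxyaluminate, and iodinolysis with retention should give the iodoalkene with I cis to C2, which fixes the later (3Z) ring geometry.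

Step 6
Reactants: 8 (2Z,4R,6R)-1-(TBDPS-oxy)-2-iodo-6-methyl-8-(TES-oxy)oct-2-ene-4,6-diol
Product: 9 (4R,6R)-4-[(1Z)-3-(TBDPS-oxy)-2-iodoprop-1-en-1-yl]-2,2,6-trimethyl-6-[2-(TES-oxy)ethyl]-1,3-dioxane
Conditions: 2-methoxypropene, PPTS (cat.), 4 Å MS, CH2Cl2, 0 °C
Reagents that add atoms: 2-methoxypropene, COC(C)=C
Why: Acetonide formation on the syn-1,3-diol (O2/O10), giving a chair dioxane with both chain branches equatorial; it protects the two hydroxyls that are free in the target.

Step 7
Reactants: 9 (4R,6R)-4-[(1Z)-3-(TBDPS-oxy)-2-iodoprop-1-en-1-yl]-2,2,6-trimethyl-6-[2-(TES-oxy)ethyl]-1,3-dioxane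
Product: 10 2-[(4S,6R)-6-[(1Z)-3-(TBDPS-oxy)-2-iodoprop-1-en-1-yl]-2,2,4-trimethyl-1,3-dioxan-4-yl]acetaldehyde
Conditions: (COCl)2, DMSO, CH2Cl2, −78 → −40 °C; Et3N, −78 → 0 °C; used at once
Reagents that add atoms: none
Why: Swern oxidation with in situ cleavage of the primary TES ether, a known selective conversion of primary triethylsilyl ethers into aldehydes.

Step 8
Reactants: 10 2-[(4S,6R)-6-[(1Z)-3-(TBDPS-oxy)-2-iodoprop-1-en-1-yl]-2,2,4-trimethyl-1,3-dioxan-4-yl]acetaldehyde; 11 1-methoxy-4-[(prop-2-yn-1-yloxy)methyl]benzene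
Product: 14 (2S,3E)-1-[(4R,6R)-6-[(1Z)-3-(TBDPS-oxy)-2-iodoprop-1-en-1-yl]-2,2,4-trimethyl-1,3-dioxan-4-yl]-5-(PMB-oxy)pent-3-en-2-ol, via alkenylborane 12 (not isolated), via alkenyl(ethyl)zinc 13 (not isolated)
Conditions: 11, Cy2BH (from BH3·SMe2, cyclohexene), toluene, 0 → 23 °C; Et2Zn, (+)-MIB (5 mol %), −78 °C; then 10, −20 → 0 °C; aq. NH4Cl
Reagents that add atoms: none
Why: Syn-hydroboration, B-to-Zn transmetalation and amino-alcohol-catalysed asymmetric alkenylzinc addition to the aldehyde; the (E)-alkene comes from the hydroboration and the ligand enantiomer is chosen for Re-face attack, which should give the (8S) carbinol (epimeric to the target at C8 by design).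

Step 9
Reactants: 15 tert-butyl 2-(dimethoxyphosphoryl)acetate
Product: 16 sodium methyl (2-tert-butoxy-2-oxoethyl)phosphonate
Conditions: NaI, acetone, reflux; salt collected by filtration
Reagents that add atoms: sodium iodide, [Na+].[I-]
Why: SN2 mono-demethylation of a dimethyl phosphonate by iodide; the monoanion formed resists a second dealkylation.

Step 10
Reactants: 14 (2S,3E)-1-[(4R,6R)-6-[(1Z)-3-(TBDPS-oxy)-2-iodoprop-1-en-1-yl]-2,2,4-trimethyl-1,3-dioxan-4-yl]-5-(PMB-oxy)pent-3-en-2-ol; 16 sodium methyl (2-tert-butoxy-2-oxoethyl)phosphonate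
Product: 18 tert-butyl 2-[methoxy(alkoxy)phosphoryl]acetate in which the alkoxy group is the C8 oxygen of 14 (P-epimers), via phosphonochloridate 17 (not isolated)
Conditions: 16, (COCl)2, DMF (cat.), CH2Cl2, 0 → 23 °C, evaporate; then 14, Et3N, DMAP (cat.), CH2Cl2, 0 → 23 °C
Reagents that add atoms: none
Why: Conversion of the phosphonate salt into its chloridate and O-phosphonylation of the secondary allylic alcohol (standard mixed phosphonate ester synthesis); C8 is not touched.

Step 11
Reactants: 18 tert-butyl 2-[methoxy(alkoxy)phosphoryl]acetate of alcohol 14 (P-epimers)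
Product: 19 cis-fused phostone-lactone (6S,7S,8S,11R; P-epimers) bearing CH2OPMB on C6
Conditions: Mn(OAc)3·2H2O (2.5 equiv), Cu(OAc)2·H2O (1 equiv), KOAc, degassed AcOH–MeCN (1:1), 0.02 M, 50 °C; stopped when 18 is consumed
Reagents that add atoms: none
Why: Proposed new method: Mn(III) oxidation of the phosphonoacetate enolate gives the electrophilic C11 radical, which closes the 1,2-oxaphospholane ring (O8–C8–C7–C11–P) by 5-exo-trig attack on C7 of the (E)-alkene; the C6 radical is then oxidised by Cu(II) and the organocopper(III)/cation is captured by the cis-disposed ester carbonyl oxygen (five-membered closure onto C6, loss of isobutene), which closes the butyrolactone (O6–C6–C7–C11–C12) and so forms O–C6 and C11–C7 in one operation. The closest known reaction is the Mn(OAc)3/Cu(OAc)2 oxidative cyclisation of allylic malonates to cis-fused bis-γ-lactones; the new element is the P–O8 phosphonate tether in place of the acyl tether, which is reasonable because α-phosphono ester radicals behave like malonyl radicals and the 5-exo geometry is retained. C7 is set by C8: with H8 eclipsing the alkene (A1,3 strain) the tethered radical adds to the face syn to O8, which puts C9 and C6 trans on the oxaphospholane (4-substituent rule for 5-hexenyl radical closures, chair-like transition state). C11 is fixed by the obligatory cis ring fusion and C6 is set by C7, because the CH2OPMB group takes the convex face of the cis-bicyclo[3.3.0] system and so ends trans to C8 on the lactone; phosphorus forms as both epimers, which does not matter because it is lost later. The step needs 5-exo over 6-endo closure (1,2-disubstituted alkene, five-membered transition state), attack on C6=C7 and not on the remote electron-poor iodoalkene (proximity), and lactonisation of the C6 radical over β-hydride elimination (ester carbonyl held 1,3 to C6 on the rigid bicycle, Cu(II) present).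

Step 12
Reactants: 19 cis-fused phostone-lactone bearing CH2OPMB on C6
Product: 20 phostone-lactone primary alcohol (C5H2OH)
Conditions: DDQ, CH2Cl2–pH 7 buffer (10:1), 0 °C
Reagents that add atoms: none
Why: Oxidative cleavage of the PMB ether by DDQ; silyl ether, acetonide, iodoalkene and the phosphonate are inert to it.

Step 13
Reactants: 20 phostone-lactone primary alcohol
Product: 21 phostone-lactone aldehyde (C5H=O)
Conditions: Dess–Martin periodinane, pyridine, CH2Cl2, 0 → 23 °C; used at once
Reagents that add atoms: none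
Why: Dess–Martin oxidation under buffered, non-epimerising conditions gives the α-acyloxy aldehyde.

Step 14
Reactants: 21 phostone-lactone aldehyde
Product: 22 macrocyclic C5 alcohol (cyclodec-3-ene; C5 epimers)
Conditions: CrCl2 (10 equiv), NiCl2 (cat.), DMSO–THF (3:1), slow addition to 2 mM, 23 °C
Reagents that add atoms: none
Why: Nozaki–Hiyama–Kishi macrocyclisation (Ni-catalysed formation of the alkenylchromium(III) from the C4 iodide and addition to the C5 aldehyde) closes the ten-membered ring with retention of the (3Z) geometry; C5 is expected as an epimer mixture (Felkin–Anh addition anti to O6 would favour 5R), and both epimers converge in step 15.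

Step 15
Reactants: 22 macrocyclic C5 alcohol (C5 epimers)
Product: 23 macrocyclic (3Z)-enone (C5 ketone)
Conditions: Dess–Martin periodinane, pyridine, CH2Cl2, 0 °C
Reagents that add atoms: none
Why: Dess–Martin oxidation of the allylic alcohol removes the uncontrolled C5 centre without touching C6.

Step 16
Reactants: 23 macrocyclic (3Z)-enone
Product: 24 macrocyclic (5S)-allylic alcohol
Conditions: (S)-Me-CBS oxazaborolidine (0.3 equiv), catecholborane, toluene–CH2Cl2, −78 °C
Reagents that add atoms: none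
Why: Corey–Bakshi–Shibata reduction of the enone with the α-branched alkenyl group (C4) as the large substituent should give 5S; this is matched with the Felkin–Anh preference for hydride attack anti to the C6–O6 bond.

Step 17
Reactants: 24 macrocyclic (5S)-allylic alcohol
Product: 26 macrocyclic 5,15-diacetate, via diol 25 (not isolated)
Conditions: HF·pyridine, pyridine, THF, 0 → 23 °C; MeOSiMe3 quench, evaporate; then Ac2O, pyridine, DMAP (cat.), CH2Cl2, 0 °C
Reagents that add atoms: acetic anhydride, CC(=O)OC(C)=O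
Why: Fluoride cleavage of the primary TBDPS ether (the acetonide survives buffered HF) followed by acetylation of both liberated hydroxyls installs the two acetates of the target.

Step 18
Reactants: 26 macrocyclic 5,15-diacetate
Product: 27 C11 dimethyl phosphonate with free (8S)-hydroxyl (C11 epimers)
Conditions: Et3N, MeOH–CH2Cl2, 0 → 23 °C; used at once
Reagents that add atoms: methanol, CO
Why: Strain-accelerated methanolysis of the five-membered cyclic phosphonate at phosphorus with departure of the ring oxygen O8, which is orders of magnitude faster than attack at the acetates or the γ-lactone; no carbon stereocentre is touched and P becomes achiral.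

Step 19
Reactants: 28 ethyl but-2-ynoate
Product: 30 ethyl (2Z)-2-(hydroxymethyl)but-2-enoate, via alkenylalane 29 (not isolated)
Conditions: DIBAL-H, NMO, THF, 0 °C; then monomeric CH2O (from paraformaldehyde), 0 → 23 °C
Reagents that add atoms: formaldehyde, C=O
Why: Syn-hydroalumination of the ynoate puts Al on the α-carbon, and trapping by formaldehyde with retention should give the (Z)-alkene with ester and methyl cis (sarracinate geometry).

Step 20
Reactants: 30 ethyl (2Z)-2-(hydroxymethyl)but-2-enoate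
Product: 31 (2Z)-2-(hydroxymethyl)but-2-enoic acid
Conditions: LiOH, THF–H2O, 0 → 23 °C; then 1 M HCl
Reagents that add atoms: lithium hydroxide, [Li+].[OH-]
Why: Saponification of the ethyl ester under mild conditions that should keep the alkene geometry.

Step 21
Reactants: 31 (2Z)-2-(hydroxymethyl)but-2-enoic acid
Product: 32 (2Z)-2-(acetoxymethyl)but-2-enoic acid
Conditions: Ac2O, pyridine, DMAP (cat.), CH2Cl2, 0 °C; aqueous work-up
Reagents that add atoms: acetic anhydride, CC(=O)OC(C)=O
Why: O-acetylation of the primary allylic alcohol; the aqueous work-up returns the free acid.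

Step 22
Reactants: 27 C11 dimethyl phosphonate with free (8S)-hydroxyl; 32 (2Z)-2-(acetoxymethyl)but-2-enoic acid
Product: 33 (8R)-ester of 27 with acid 32
Conditions: PPh3, DIAD, toluene, 0 → 23 °C
Reagents that add atoms: none
Why: Mitsunobu esterification proceeds by SN2 displacement of the C8 oxyphosphonium by the carboxylate, inverting 8S to the 8R configuration of the target without exposing the (Z)-acid to acyl-activating conditions.

Step 23
Reactants: 33 (8R)-ester of 27 with acid 32
Product: 34 α-methylene lactone acetonide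
Conditions: K2CO3, 37 % aq. HCHO, THF, 0 °C, short reaction time
Reagents that add atoms: formaldehyde, C=O
Why: Horner–Wadsworth–Emmons methylenation of the α-phosphono-γ-lactone with formaldehyde, a standard route to α-methylene-γ-butyrolactones; it is fast enough at 0 °C to spare the acetates.

Step 24
Reactants: 34 α-methylene lactone acetonide
Product: 35 target (2R,3Z,5S,6S,7R,8R,10S)
Conditions: AcOH–THF–H2O (3:1:1), 40 °C
Reagents that add atoms: none
Why: Mild acid hydrolysis of the isopropylidene acetal releases the C2 and C10 hydroxyls; the acetates, the enoate and the α-methylene lactone are stable to aqueous acetic acid.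

**Compound list**

1 | (R)-mevalonolactone, (4R)-4-hydroxy-4-methyloxan-2-one | C[C@@]1(O)CCOC(=O)C1 | starting material
2 | (3R)-3,5-dihydroxy-N-methoxy-N,3-dimethylpentanamide | CON(C)C(=O)C[C@](C)(O)CCO | intermediate
3 | (3R)-3-hydroxy-N-methoxy-N,3-dimethyl-5-(triethylsilyloxy)pentanamide | CON(C)C(=O)C[C@](C)(O)CCO[Si](CC)(CC)CC | intermediate
4 | tert-butyldiphenyl(prop-2-yn-1-yloxy)silane | C#CCO[Si](c1ccccc1)(c1ccccc1)C(C)(C)C | starting material
5 | (6R)-1-(tert-butyldiphenylsilyloxy)-6-hydroxy-6-methyl-8-(triethylsilyloxy)oct-2-yn-4-one | CC[Si](CC)(CC)OCC[C@@](C)(O)CC(=O)C#CCO[Si](c1ccccc1)(c1ccccc1)C(C)(C)C | intermediate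
6 | (4R,6R)-1-(tert-butyldiphenylsilyloxy)-6-methyl-8-(triethylsilyloxy)oct-2-yne-4,6-diol (2R,10R in target numbering) | CC[Si](CC)(CC)OCC[C@@](C)(O)C[C@@H](O)C#CCO[Si](c1ccccc1)(c1ccccc1)C(C)(C)C | intermediate
7 | sodium alkenylaluminate: five-membered ring O2–Al–C4=C3–C2, two 2-methoxyethoxy ligands on Al (tertiary OH drawn free) | CC[Si](CC)(CC)OCC[C@@](C)(O)C[C@H]1O[Al-](OCCOC)(OCCOC)C(CO[Si](c2ccccc2)(c2ccccc2)C(C)(C)C)=C1.[Na+] | intermediate
8 | (2Z,4R,6R)-1-(tert-butyldiphenylsilyloxy)-2-iodo-6-methyl-8-(triethylsilyloxy)oct-2-ene-4,6-diol | CC[Si](CC)(CC)OCC[C@@](C)(O)C[C@@H](O)/C=C(/CO[Si](c1ccccc1)(c1ccccc1)C(C)(C)C)I | intermediate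
9 | (4R,6R)-4-[(1Z)-3-(tert-butyldiphenylsilyloxy)-2-iodoprop-1-en-1-yl]-2,2,6-trimethyl-6-[2-(triethylsilyloxy)ethyl]-1,3-dioxane | CC[Si](CC)(CC)OCC[C@]1(C)C[C@H](/C=C(/CO[Si](c2ccccc2)(c2ccccc2)C(C)(C)C)I)OC(C)(C)O1 | intermediate
10 | 2-[(4S,6R)-6-[(1Z)-3-(tert-butyldiphenylsilyloxy)-2-iodoprop-1-en-1-yl]-2,2,4-trimethyl-1,3-dioxan-4-yl]acetaldehyde | O=CC[C@]1(C)C[C@H](/C=C(/CO[Si](c2ccccc2)(c2ccccc2)C(C)(C)C)I)OC(C)(C)O1 | intermediate
11 | 1-methoxy-4-[(prop-2-yn-1-yloxy)methyl]benzene (PMB propargyl ether) | C#CCOCc1ccc(OC)cc1 | starting material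
12 | dicyclohexyl[(1E)-3-(4-methoxybenzyloxy)prop-1-en-1-yl]borane | COc1ccc(COC/C=C/B(C2CCCCC2)C2CCCCC2)cc1 | intermediate
13 | ethyl[(1E)-3-(4-methoxybenzyloxy)prop-1-en-1-yl]zinc | CC[Zn]/C=C/COCc1ccc(OC)cc1 | intermediate
14 | (2S,3E)-1-[(4R,6R)-6-[(1Z)-3-(tert-butyldiphenylsilyloxy)-2-iodoprop-1-en-1-yl]-2,2,4-trimethyl-1,3-dioxan-4-yl]-5-(4-methoxybenzyloxy)pent-3-en-2-ol (2R,8S,10R in target numbering) | COc1ccc(COC/C=C/[C@@H](O)C[C@]2(C)C[C@H](/C=C(/CO[Si](c3ccccc3)(c3ccccc3)C(C)(C)C)I)OC(C)(C)O2)cc1 | intermediate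
15 | tert-butyl 2-(dimethoxyphosphoryl)acetate | COP(=O)(OC)CC(=O)OC(C)(C)C | starting material
16 | sodium methyl (2-tert-butoxy-2-oxoethyl)phosphonate | [Na+].COP(=O)([O-])CC(=O)OC(C)(C)C | intermediate
17 | tert-butyl 2-[chloro(methoxy)phosphoryl]acetate | COP(=O)(Cl)CC(=O)OC(C)(C)C | intermediate
18 | tert-butyl 2-[methoxy({(2S,3E)-1-[(4S,6R)-6-[(1Z)-3-(tert-butyldiphenylsilyloxy)-2-iodoprop-1-en-1-yl]-2,2,4-trimethyl-1,3-dioxan-4-yl]-5-(4-methoxybenzyloxy)pent-3-en-2-yl}oxy)phosphoryl]acetate, both P-epimers | COc1ccc(COC/C=C/[C@@H](OP(=O)(OC)CC(=O)OC(C)(C)C)C[C@]2(C)C[C@H](/C=C(/CO[Si](c3ccccc3)(c3ccccc3)C(C)(C)C)I)OC(C)(C)O2)cc1 | intermediate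
19 | phostone-lactone: cis-fused bicycle of 2-methoxy-2-oxo-1,2-oxaphospholane (O8–C8–C7–C11–P) and γ-butyrolactone (O6–C6–C7–C11–C12=O) sharing C7–C11; CH2OPMB on C6 trans to C8; on C8 the CH2 link to the (4S,6R)-dioxane of 10, trans to C6; (2R,6S,7S,8S,10S,11R), P-epimers | COc1ccc(COC[C@H]2OC(=O)[C@H]3[C@@H]2[C@H](C[C@]4(C)C[C@H](/C=C(/CO[Si](c5ccccc5)(c5ccccc5)C(C)(C)C)I)OC(C)(C)O4)OP3(=O)OC)cc1 | intermediate
20 | phostone-lactone primary alcohol: 19 with CH2OH on C6 | OC[C@H]1OC(=O)[C@H]2[C@@H]1[C@H](C[C@]3(C)C[C@H](/C=C(/CO[Si](c4ccccc4)(c4ccccc4)C(C)(C)C)I)OC(C)(C)O3)OP2(=O)OC | intermediate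
21 | phostone-lactone aldehyde: 19 with CHO (C5) on C6 | O=C[C@H]1OC(=O)[C@H]2[C@@H]1[C@H](C[C@]3(C)C[C@H](/C=C(/CO[Si](c4ccccc4)(c4ccccc4)C(C)(C)C)I)OC(C)(C)O3)OP2(=O)OC | intermediate
22 | macrocyclic alcohol: (3Z)-cyclodec-3-ene ring C1–C10 with the C2/C10 acetonide, CH2OTBDPS on C4, OH on C5 (both epimers), the γ-lactone at C6–C7 and the oxaphospholane at C7–C8 as in 19; (2R,6S,7S,8S,10S,11R) | OC1[C@H]2OC(=O)[C@H]3[C@@H]2[C@H](C[C@]4(C)C[C@@H](OC(C)(C)O4)/C=C1/CO[Si](c5ccccc5)(c5ccccc5)C(C)(C)C)OP3(=O)OC | intermediate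
23 | macrocyclic enone: 22 with C5 ketone; (2R,3Z,6S,7S,8S,10S,11R) | O=C1[C@H]2OC(=O)[C@H]3[C@@H]2[C@H](C[C@]4(C)C[C@@H](OC(C)(C)O4)/C=C1/CO[Si](c5ccccc5)(c5ccccc5)C(C)(C)C)OP3(=O)OC | intermediate
24 | macrocyclic (5S)-alcohol: 22 as the single 5S epimer; (2R,3Z,5S,6S,7S,8S,10S,11R) | O[C@@H]1[C@H]2OC(=O)[C@H]3[C@@H]2[C@H](C[C@]4(C)C[C@@H](OC(C)(C)O4)/C=C1/CO[Si](c5ccccc5)(c5ccccc5)C(C)(C)C)OP3(=O)OC | intermediate
25 | macrocyclic 5,15-diol: 24 without the TBDPS group | O[C@@H]1[C@H]2OC(=O)[C@H]3[C@@H]2[C@H](C[C@]4(C)C[C@@H](OC(C)(C)O4)/C=C1/CO)OP3(=O)OC | intermediate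
26 | macrocyclic 5,15-diacetate: 25 with both hydroxyls acetylated; (2R,3Z,5S,6S,7S,8S,10S,11R) | CC(=O)O[C@@H]1[C@H]2OC(=O)[C@H]3[C@@H]2[C@H](C[C@]4(C)C[C@@H](OC(C)(C)O4)/C=C1/COC(C)=O)OP3(=O)OC | intermediate
27 | ring-opened phosphonate: 5,15-diacetoxy-11-(dimethoxyphosphoryl)-8-hydroxy-2,10-O-isopropylidene-13-nor-germacr-3-en-6,12-olide; (2R,3Z,5S,6S,7R,8S,10R), C11 epimers | CC(=O)O[C@@H]1[C@H]2OC(=O)C(P(=O)(OC)OC)[C@@H]2[C@@H](O)C[C@]3(C)C[C@@H](OC(C)(C)O3)/C=C1/COC(C)=O | intermediate
28 | ethyl but-2-ynoate | CC#CC(=O)OCC | starting material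
29 | ethyl (2E)-2-(diisobutylalumanyl)but-2-enoate (Al cis to H3) | CCOC(=O)/C(=C\C)[Al](CC(C)C)CC(C)C | intermediate
30 | ethyl (2Z)-2-(hydroxymethyl)but-2-enoate | CCOC(=O)/C(=C\C)CO | intermediate
31 | (2Z)-2-(hydroxymethyl)but-2-enoic acid | OC(=O)/C(=C\C)CO | intermediate
32 | (2Z)-2-(acetoxymethyl)but-2-enoic acid | OC(=O)/C(=C\C)COC(C)=O | intermediate
33 | 8-ester: 27 with O8 acylated by 32 and C8 inverted; (2R,3Z,5S,6S,7R,8R,10S), C11 epimers | CC(=O)O[C@@H]1[C@H]2OC(=O)C(P(=O)(OC)OC)[C@@H]2[C@H](OC(=O)/C(=C\C)COC(C)=O)C[C@]3(C)C[C@@H](OC(C)(C)O3)/C=C1/COC(C)=O | intermediate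
34 | α-methylene lactone acetonide: the target with O2 and O10 joined as isopropylidene acetal; (2R,3Z,5S,6S,7R,8R,10S) | CC(=O)O[C@@H]1[C@H]2OC(=O)C(=C)[C@@H]2[C@H](OC(=O)/C(=C\C)COC(C)=O)C[C@]3(C)C[C@@H](OC(C)(C)O3)/C=C1/COC(C)=O | intermediate
35 | target: (2R,3Z,5S,6S,7R,8R,10S)-5,15-diacetoxy-8-[(2Z)-2-(acetoxymethyl)but-2-enoyloxy]-2,10-dihydroxygermacra-3,11(13)-dien-6,12-olide | C=C1C(=O)O[C@H]2[C@H]1[C@H](OC(=O)/C(=C\C)COC(C)=O)C[C@@](C)(O)C[C@@H](O)/C=C(/COC(C)=O)[C@@H]2OC(C)=O | target

**Step count and risks**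

Total step count: 24. Longest linear sequence: 20 steps (steps 1–8, 10–18, 22–24, from (R)-mevalonolactone).

Steps most likely to fail:

1. Step 11 (Proposed new method). What may go wrong: slow Mn(III) enolisation of the less acidic phosphonoacetate; diversion of the C6 radical into Cu-mediated β-hydride elimination instead of lactonisation; over-oxidation at the still acidic C11–H of the product. Fallback (known reaction types, two-stage atom-transfer route): it sets out from 18 and returns at 19. C-Iodination of 18 (NaH, N-iodosuccinimide, THF, −78 °C) should give the α-iodophosphonoacetate F1. Iodine atom-transfer radical cyclisation of the Kharasch type (Et3B, air, benzene, 23 °C) should then give the cyclised C6 iodide F2 with the same tether-controlled C7 configuration. Silver-assisted ionisation of the iodide (AgOTf, 2,6-di-tert-butylpyridine, CH2Cl2) lets the tert-butyl ester close onto C6 from the convex face with loss of isobutene, which gives 19.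

2. Step 14. What may go wrong: ring closure too slow against protonation of the alkenylchromium by the acidic C11–H or against intermolecular coupling, because the ten-membered ring must form on a chain stiffened by the bicycle and the dioxane. Fallback (ketone-forming macrocyclisation instead of carbonyl addition): it sets out from 21 and returns at 23, so steps 14 and 15 are by-passed. Pinnick oxidation of 21 (NaClO2, NaH2PO4, 2-methyl-2-butene) should give the carboxylic acid F3, and 2,2'-dipyridyl disulfide/PPh3 the S-(2-pyridyl) thioester F4. Ni/Zr-mediated coupling of the thioester with the alkenyl iodide (NiBr2·dtbbpy cat., Cp2ZrCl2, Zn, DMI–THF, high dilution) should then give the enone 23 directly.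

3. Step 22. What may go wrong: slow substitution at the hindered C8 oxyphosphonium (flanked by C7 and the neopentyl-like C9), leading to elimination or recovered alcohol, and 6,12 → 8,12 translactonisation of 27 on standing. Fallback (redox inversion, then acylation with retention): it sets out from 27 and returns at 33. Dess–Martin oxidation should give the C8 ketone F5. Luche reduction (NaBH4, CeCl3, MeOH–CH2Cl2, −78 °C), with hydride entering anti to the C7–C11 branch, should give the (8R)-alcohol F6. Yamaguchi esterification with 32 (2,4,6-trichlorobenzoyl chloride, Et3N; then DMAP, toluene, 0 °C to limit Z to E isomerisation) gives 33.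

Further compounds
F1 | step 11 | α-iodophosphonoacetate: 18 with iodine on the carbon between P and the ester (epimers) | COc1ccc(COC/C=C/[C@@H](OP(=O)(OC)C(I)C(=O)OC(C)(C)C)C[C@]2(C)C[C@H](/C=C(/CO[Si](c3ccccc3)(c3ccccc3)C(C)(C)C)I)OC(C)(C)O2)cc1
F2 | step 11 | cyclised iodide: 2-methoxy-2-oxo-1,2-oxaphospholane with tert-butyl ester on C11 and CH(I)CH2OPMB on C7 (C6, C11 and P epimers; 7S,8S) | COc1ccc(COCC(I)[C@H]2[C@H](C[C@]3(C)C[C@H](/C=C(/CO[Si](c4ccccc4)(c4ccccc4)C(C)(C)C)I)OC(C)(C)O3)OP(=O)(OC)C2C(=O)OC(C)(C)C)cc1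
F3 | step 14 | phostone-lactone carboxylic acid: 21 with CO2H in place of CHO | OC(=O)[C@H]1OC(=O)[C@H]2[C@@H]1[C@H](C[C@]3(C)C[C@H](/C=C(/CO[Si](c4ccccc4)(c4ccccc4)C(C)(C)C)I)OC(C)(C)O3)OP2(=O)OC
F4 | step 14 | S-(pyridin-2-yl) thioester of F3 | O=C(Sc1ccccn1)[C@H]1OC(=O)[C@H]2[C@@H]1[C@H](C[C@]3(C)C[C@H](/C=C(/CO[Si](c4ccccc4)(c4ccccc4)C(C)(C)C)I)OC(C)(C)O3)OP2(=O)OC
F5 | step 22 | C8 ketone of 27 | CC(=O)O[C@@H]1[C@H]2OC(=O)C(P(=O)(OC)OC)[C@@H]2C(=O)C[C@]3(C)C[C@@H](OC(C)(C)O3)/C=C1/COC(C)=O
F6 | step 22 | (8R)-alcohol, the C8 epimer of 27 | CC(=O)O[C@@H]1[C@H]2OC(=O)C(P(=O)(OC)OC)[C@@H]2[C@H](O)C[C@]3(C)C[C@@H](OC(C)(C)O3)/C=C1/COC(C)=O
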